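**Retrosynthetic overview** (flavanone numbering)

- The strategy rests on one feature: ring C is joined to ring A through two neighbouring ring-A carbons, C8a (bearing O1) and C4a (bearing the C4 carbonyl), which lie between the alkylated C8 and the oxygenated C5. This is the substitution pattern of an aryne C4a≡C8a.
- Key disconnection: O1–C8a and C4–C4a are made in one operation from an ortho-silylaryl triflate of ring A (C8 side chain already in place) and an (S)-beta-hydroxy acyl donor that carries ring B and C2. Ring C is the only ring formed; rings A and B are bought as arenes.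
- Silyl triflate: phloroglucinol → bis-MOM phenol → N-isopropyl carbamate → two directed ortho-metalations in one flask (SiMe3, then I) → Negishi coupling with the side-chain alkylzinc → carbamate cleavage and triflation.
- Side chain: (S)-3-bromo-2-methylpropan-1-ol supplies the methyl-bearing centre; carboxylation, Evans prenylation (second centre), reduction and iodination follow.
- Acyl donor: 2,4-dihydroxyacetophenone → beta-keto ester → asymmetric transfer hydrogenation (sets C2) → Weinreb amide. One acid treatment at the end removes the three aryl MOM ethers and the silyl ether.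

Key step: step 17

**Remarks on the chemistry**

- (a) The primary hydroxyl of the side chain is carried as a tert-butyldimethylsilyl ether, because an alkyl MOM ether would need much stronger acid at the end than the three aryl MOM ethers.
- (b) The (S)-hydroxy methyl ester is converted into its N-methoxy-N-methyl amide before the aryne step. The ring-C carbonyl then stays masked as a hemiaminal alkoxide until work-up, so no enolisable flavanone meets alkoxide or fluoride.
- (c) (S)-3-Bromo-2-methylpropan-1-ol is assumed to be purchasable; it is otherwise available from the (S)-Roche ester.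
- (d) The CIP descriptors of the side-chain centres change along the route only because substituent priorities change; no bond at these centres is broken after they are set.

**Route**

Step 1
Reactants: 1 (S)-3-bromo-2-methylpropan-1-ol
Product: 2 [(2S)-3-bromo-2-methylpropoxy](tert-butyl)dimethylsilane
Conditions: TBSCl, imidazole, CH2Cl2, 0 °C → rt
Reagents that add atoms: tert-butyldimethylsilyl chloride, CC(C)(C)[Si](C)(C)Cl
Why: Standard silyl ether formation at a primary alcohol, which leaves the stereocenter and the primary bromide untouched.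

Step 2
Reactants: 2 [(2S)-3-bromo-2-methylpropoxy](tert-butyl)dimethylsilane
Product: 4 (3R)-4-(tert-butyldimethylsilyloxy)-3-methylbutanoic acid, via Grignard reagent 3 (not isolated)
Conditions: Mg turnings (BrCH2CH2Br activation), THF, 40 °C; then CO2, −40 °C → rt; aq. HCl to pH 3, 0 °C
Reagents that add atoms: carbon dioxide, O=C=O
Why: Grignard formation and carboxylation add the carbon that later becomes the benzylic CH2 on C8, and the gamma-silyloxy organomagnesium does not affect the remote stereocenter.

Step 3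
Reactants: 4 (3R)-4-(tert-butyldimethylsilyloxy)-3-methylbutanoic acid, 5 (4S)-4-benzyl-1,3-oxazolidin-2-one
Product: 7 (4S)-4-benzyl-3-[(3R)-4-(tert-butyldimethylsilyloxy)-3-methylbutanoyl]-1,3-oxazolidin-2-one, via mixed pivalic anhydride 6 (not isolated)
Conditions: t-BuCOCl, Et3N, THF, −20 °C; then LiCl, 5, −20 °C → rt
Reagents that add atoms: none
Why: N-Acylation of the oxazolidinone through the mixed pivalic anhydride installs the Evans auxiliary under conditions too mild to disturb the silyl ether.

Step 4
Reactants: 7 (4S)-4-benzyl-3-[(3R)-4-(tert-butyldimethylsilyloxy)-3-methylbutanoyl]-1,3-oxazolidin-2-one, 8 1-bromo-3-methylbut-2-ene (prenyl bromide)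
Product: 10 (4S)-4-benzyl-3-[(2S)-2-[(2R)-1-(tert-butyldimethylsilyloxy)propan-2-yl]-5-methylhex-4-enoyl]-1,3-oxazolidin-2-one, via sodium Z-enolate 9 (not isolated)
Conditions: NaN(SiMe3)2, THF, −78 °C; then 8 (3 equiv), −78 → −40 °C
Reagents that add atoms: none
Why: Evans alkylation, in which the chelated sodium Z-enolate is attacked by the allylic bromide on the face opposite the benzyl group of the (S)-auxiliary, setting the prenyl-bearing center as (S) (it is (2R) in the target once the carbonyl carbon has become the benzylic CH2) with the auxiliary overriding any bias from the adjacent methyl-bearing center.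

Step 5
Reactants: 10 (4S)-4-benzyl-3-[(2S)-2-[(2R)-1-(tert-butyldimethylsilyloxy)propan-2-yl]-5-methylhex-4-enoyl]-1,3-oxazolidin-2-one
Product: 11 (2S)-2-[(2R)-1-(tert-butyldimethylsilyloxy)propan-2-yl]-5-methylhex-4-en-1-ol
Conditions: LiBH4, MeOH (1 equiv), THF/Et2O, 0 °C
Reagents that add atoms: none
Why: Reductive cleavage of the N-acyl oxazolidinone by hydride reduction of the exocyclic carbonyl gives the primary alcohol without epimerising the alpha center and returns the auxiliary.

Step 6
Reactants: 11 (2S)-2-[(2R)-1-(tert-butyldimethylsilyloxy)propan-2-yl]-5-methylhex-4-en-1-ol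
Product: 12 tert-butyl{[(2R,3S)-3-(iodomethyl)-2,6-dimethylhept-5-en-1-yl]oxy}dimethylsilane
Conditions: PPh3, imidazole, I2, CH2Cl2, 0 °C → rt
Reagents that add atoms: iodine, II
Why: Appel-type iodination converts the primary alcohol into the iodide by SN2 at a non-stereogenic carbon under buffered conditions that spare the silyl ether and the trisubstituted alkene.

Step 7
Reactants: 13 benzene-1,3,5-triol (phloroglucinol)
Product: 14 3,5-bis(methoxymethoxy)phenol
Conditions: MOMCl (2.0 equiv), i-Pr2NEt (2.2 equiv), CH2Cl2/DMF, 0 °C → rt; chromatography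
Reagents that add atoms: chloromethyl methyl ether, COCCl
Why: Williamson-type O-alkylation with two equivalents of MOMCl should give the bis-ether as the main component of a statistical mixture, from which it is separated while the mono- and tris-ethers are recycled.

Step 8
Reactants: 14 3,5-bis(methoxymethoxy)phenol
Product: 15 3,5-bis(methoxymethoxy)phenyl N-isopropylcarbamate
Conditions: i-PrNCO, Et3N (cat.), CH2Cl2, rt
Reagents that add atoms: isopropyl isocyanate, CC(C)N=C=O
Why: Base-catalysed addition of the phenol to the isocyanate gives a carbamate that is both the strongest ortho-directing group on the ring and a phenol protecting group removable with mild base.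

Step 9
Reactants: 15 3,5-bis(methoxymethoxy)phenyl N-isopropylcarbamate
Product: 21 2-iodo-3,5-bis(methoxymethoxy)-6-(trimethylsilyl)phenyl N-isopropylcarbamate, via N-silyl carbamate 16 (not isolated), via first aryllithium 17 (not isolated), via N-silyl arylsilane 18 (not isolated), via second aryllithium 19 (not isolated), via N-silyl aryl iodide 20 (not isolated)
Conditions: TBSOTf (1.05 equiv), TMEDA (3 equiv), Et2O, 0 °C → rt; n-BuLi (1.1 equiv), −78 °C; Me3SiCl (1.1 equiv), −78 → −20 °C; n-BuLi (1.3 equiv), −78 °C; I2 (1.5 equiv, THF), −78 °C; aq. Na2S2O3, then aq. citric acid (pH 4)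
Reagents that add atoms: chlorotrimethylsilane, C[Si](C)(C)Cl; iodine, II
Why: Two successive directed ortho-metalations under a single transient N-silylation, in which the N-silylated carbamate as the strongest director steers the first lithiation at −78 °C to a position it shares with one MOM ether (two equivalent sites) rather than to the position between the two MOM ethers, Me3SiCl (charged to match the n-BuLi so that none is left over) traps that aryllithium, the second lithiation then takes the one remaining position flanked by the carbamate and a MOM ether (the aryl–SiMe3 bond is inert to n-BuLi), iodine traps it, and the mildly acidic work-up removes the N-silyl group.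

Step 10
Reactants: 12 tert-butyl{[(2R,3S)-3-(iodomethyl)-2,6-dimethylhept-5-en-1-yl]oxy}dimethylsilane, 21 2-iodo-3,5-bis(methoxymethoxy)-6-(trimethylsilyl)phenyl N-isopropylcarbamate
Product: 23 2-[(2R)-2-[(2R)-1-(tert-butyldimethylsilyloxy)propan-2-yl]-5-methylhex-4-en-1-yl]-3,5-bis(methoxymethoxy)-6-(trimethylsilyl)phenyl N-isopropylcarbamate, via alkylzinc iodide 22 (not isolated)
Conditions: 12 (1.3 equiv), Zn dust (BrCH2CH2Br/Me3SiCl activation), LiCl, THF, 40 °C; then 21, Pd(OAc)2 (4 mol %), SPhos (8 mol %), THF, rt → 50 °C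
Reagents that add atoms: none
Why: Negishi coupling of a primary alkylzinc iodide (from zinc insertion into the C–I bond) with the doubly ortho-substituted aryl iodide under Pd(OAc)2/SPhos, a system suited to hindered electron-rich aryl halides and tolerant of the carbamate N–H, with both side-chain stereocenters as spectators.

Step 11
Reactants: 23 2-[(2R)-2-[(2R)-1-(tert-butyldimethylsilyloxy)propan-2-yl]-5-methylhex-4-en-1-yl]-3,5-bis(methoxymethoxy)-6-(trimethylsilyl)phenyl N-isopropylcarbamate
Product: 25 2-[(2R)-2-[(2R)-1-(tert-butyldimethylsilyloxy)propan-2-yl]-5-methylhex-4-en-1-yl]-3,5-bis(methoxymethoxy)-6-(trimethylsilyl)phenyl trifluoromethanesulfonate, via silylphenol 24 (not isolated)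
Conditions: DBU, Et2NH, MeCN, 40 °C; then PhNTf2, rt
Reagents that add atoms: N-phenylbis(trifluoromethanesulfonimide), O=S(=O)(N(c1ccccc1)S(=O)(=O)C(F)(F)F)C(F)(F)F
Why: E1cB cleavage of the N–H carbamate (isopropyl isocyanate is lost and scavenged by Et2NH) frees the phenol under mild base and PhNTf2 triflates it in the same flask, so the acid-sensitive electron-rich ortho-silylphenol is never isolated.

Step 12
Reactants: 26 1-(2,4-dihydroxyphenyl)ethan-1-one
Product: 27 1-[2-hydroxy-4-(methoxymethoxy)phenyl]ethan-1-one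
Conditions: MOMCl (1.1 equiv), K2CO3, acetone, 0 °C → rt
Reagents that add atoms: chloromethyl methyl ether, COCCl
Why: Regioselective Williamson-type O-alkylation at the 4-hydroxyl, because the 2-hydroxyl is hydrogen-bonded to the ketone and much less nucleophilic.

Step 13
Reactants: 27 1-[2-hydroxy-4-(methoxymethoxy)phenyl]ethan-1-one
Product: 28 1-[2-methoxy-4-(methoxymethoxy)phenyl]ethan-1-one
Conditions: MeI, K2CO3, DMF, 40 °C
Reagents that add atoms: iodomethane, CI
Why: Williamson methylation of the remaining hydrogen-bonded phenol under more forcing conditions.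

Step 14
Reactants: 28 1-[2-methoxy-4-(methoxymethoxy)phenyl]ethan-1-one
Product: 29 methyl 3-[2-methoxy-4-(methoxymethoxy)phenyl]-3-oxopropanoate
Conditions: NaH, (MeO)2CO, THF, reflux; AcOH quench
Reagents that add atoms: dimethyl carbonate, COC(=O)OC
Why: Crossed Claisen condensation of the ketone enolate with dimethyl carbonate, driven by deprotonation of the beta-keto ester as it forms.

Step 15
Reactants: 29 methyl 3-[2-methoxy-4-(methoxymethoxy)phenyl]-3-oxopropanoate
Product: 30 methyl (3S)-3-hydroxy-3-[2-methoxy-4-(methoxymethoxy)phenyl]propanoate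
Conditions: RuCl[(S,S)-TsDPEN](p-cymene) (1 mol %), HCO2H/Et3N (5:2), 30 °C
Reagents that add atoms: none
Why: Noyori–Ikariya asymmetric transfer hydrogenation of the aryl ketone, in which the (S,S)-TsDPEN ligand directs hydride to the face that gives the (S)-benzylic alcohol (the same sense as for acetophenone) and so sets C2 of the flavanone.

Step 16
Reactants: 30 methyl (3S)-3-hydroxy-3-[2-methoxy-4-(methoxymethoxy)phenyl]propanoate
Product: 31 (3S)-3-hydroxy-N-methoxy-3-[2-methoxy-4-(methoxymethoxy)phenyl]-N-methylpropanamide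
Conditions: MeNH(OMe)·HCl, i-PrMgCl, THF, −20 → 0 °C; aq. NH4Cl
Reagents that add atoms: N,O-dimethylhydroxylamine hydrochloride, CNOC.Cl
Why: Aminolysis of the ester by the chloromagnesium amide of N,O-dimethylhydroxylamine (Weinreb amide formation) should proceed at low temperature on the magnesium alkoxide of the beta-hydroxy ester without touching the carbinol center.

Step 17
Reactants: 25 2-[(2R)-2-[(2R)-1-(tert-butyldimethylsilyloxy)propan-2-yl]-5-methylhex-4-en-1-yl]-3,5-bis(methoxymethoxy)-6-(trimethylsilyl)phenyl trifluoromethanesulfonate, 31 (3S)-3-hydroxy-N-methoxy-3-[2-methoxy-4-(methoxymethoxy)phenyl]-N-methylpropanamide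
Product: 36 (2S)-8-[(2R)-2-[(2R)-1-(tert-butyldimethylsilyloxy)propan-2-yl]-5-methylhex-4-en-1-yl]-2-[2-methoxy-4-(methoxymethoxy)phenyl]-5,7-bis(methoxymethoxy)chroman-4-one, via sodium alkoxide 32 (not isolated), via aryne 33 (not isolated), via aryl anion 34 (not isolated), via hemiaminal alkoxide 35 (not isolated)
Conditions: 31 (1.5 equiv), NaH (1.4 equiv), THF, 0 °C; then CsF (3 equiv), 18-crown-6 (3 equiv), slow addition of 25 (1.0 equiv), THF, 0 °C → rt; AcOH, then pH 5 buffer, 0 °C
Reagents that add atoms: none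
Why: Proposed new method: fluoride strips the Me3Si group from 25 with loss of triflate to give aryne 33 (C4a≡C8a), the preformed alkoxide 32 adds through oxygen at C8a (O1–C8a), and the aryl carbanion 34 thus generated at C4a attacks the tethered N-methoxy-N-methyl amide carbonyl (C4–C4a) to give hemiaminal alkoxide 35, which releases the ring-C ketone only on the acidic quench. The closest known reactions are the aryne annulation of salicylate esters to xanthones (phenoxide addition, then capture of the aryl anion by the ester), the insertion of arynes into carboxylic acid C–O bonds and the Parham cyclisation of aryllithiums onto Weinreb amides; an aliphatic beta-alkoxide carrying its own acyl acceptor has not been used in this way. Ring C is closed in the 6-exo-trig mode. No stereocenter is created: C2 comes from 31 with its C–O bond untouched, and because the carbonyl stays masked as 35 until work-up, no enolisable chromanone meets alkoxide or fluoride, which shuts off the retro-oxa-Michael opening that would racemise C2. The selectivity needed is oxygen addition at C8a and not at C4a, and it is secured by the C5 methoxymethoxy group next to C4a, whose inductive effect makes the remote carbon C8a the electrophilic end and places the developing charge at C4a, while the C8 alkyl group only slows the attack sterically. Using the amide in place of an ester also makes retro-aldol cleavage of 32 and alpha-deprotonation by 34 less favourable.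

Step 18
Reactants: 36 (2S)-8-[(2R)-2-[(2R)-1-(tert-butyldimethylsilyloxy)propan-2-yl]-5-methylhex-4-en-1-yl]-2-[2-methoxy-4-(methoxymethoxy)phenyl]-5,7-bis(methoxymethoxy)chroman-4-one
Product: 37 (2S)-5,7-dihydroxy-8-[(2R)-2-[(2R)-1-hydroxypropan-2-yl]-5-methylhex-4-en-1-yl]-2-(4-hydroxy-2-methoxyphenyl)chroman-4-one (CNP0081318.1)
Conditions: HCl (2 M aq.)/MeOH/THF, 40 °C
Reagents that add atoms: none
Why: Acid-catalysed acetal methanolysis removes the three aryl MOM ethers and the primary silyl ether in one operation under conditions mild enough to leave the trisubstituted alkene and the C2 configuration intact.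

**Compound list**

1 | (S)-3-bromo-2-methylpropan-1-ol | BrC[C@@H](C)CO | starting material
2 | [(2S)-3-bromo-2-methylpropoxy](tert-butyl)dimethylsilane | BrC[C@@H](C)CO[Si](C)(C)C(C)(C)C | intermediate
3 | [(2S)-3-(tert-butyldimethylsilyloxy)-2-methylpropyl]magnesium bromide | Br[Mg]C[C@@H](C)CO[Si](C)(C)C(C)(C)C | intermediate
4 | (3R)-4-(tert-butyldimethylsilyloxy)-3-methylbutanoic acid | OC(=O)C[C@@H](C)CO[Si](C)(C)C(C)(C)C | intermediate
5 | (4S)-4-benzyl-1,3-oxazolidin-2-one | O=C1N[C@@H](Cc2ccccc2)CO1 | starting material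
6 | (3R)-4-(tert-butyldimethylsilyloxy)-3-methylbutanoic pivalic anhydride | CC(C)(C)C(=O)OC(=O)C[C@@H](C)CO[Si](C)(C)C(C)(C)C | intermediate
7 | (4S)-4-benzyl-3-[(3R)-4-(tert-butyldimethylsilyloxy)-3-methylbutanoyl]-1,3-oxazolidin-2-one | O=C(C[C@@H](C)CO[Si](C)(C)C(C)(C)C)N1[C@@H](Cc2ccccc2)COC1=O | intermediate
8 | 1-bromo-3-methylbut-2-ene (prenyl bromide) | CC(C)=CCBr | starting material
9 | sodium Z-enolate of 7 | [Na+].[O-]/C(=C\[C@@H](C)CO[Si](C)(C)C(C)(C)C)N1[C@@H](Cc2ccccc2)COC1=O | intermediate
10 | (4S)-4-benzyl-3-[(2S)-2-[(2R)-1-(tert-butyldimethylsilyloxy)propan-2-yl]-5-methylhex-4-enoyl]-1,3-oxazolidin-2-one | O=C([C@@H](CC=C(C)C)[C@@H](C)CO[Si](C)(C)C(C)(C)C)N1[C@@H](Cc2ccccc2)COC1=O | intermediate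
11 | (2S)-2-[(2R)-1-(tert-butyldimethylsilyloxy)propan-2-yl]-5-methylhex-4-en-1-ol | OC[C@@H](CC=C(C)C)[C@@H](C)CO[Si](C)(C)C(C)(C)C | intermediate
12 | tert-butyl{[(2R,3S)-3-(iodomethyl)-2,6-dimethylhept-5-en-1-yl]oxy}dimethylsilane | IC[C@@H](CC=C(C)C)[C@@H](C)CO[Si](C)(C)C(C)(C)C | intermediate
13 | benzene-1,3,5-triol (phloroglucinol) | Oc1cc(O)cc(O)c1 | starting material
14 | 3,5-bis(methoxymethoxy)phenol | COCOc1cc(O)cc(OCOC)c1 | intermediate
15 | 3,5-bis(methoxymethoxy)phenyl N-isopropylcarbamate | CC(C)NC(=O)Oc1cc(OCOC)cc(OCOC)c1 | intermediate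
16 | 3,5-bis(methoxymethoxy)phenyl N-(tert-butyldimethylsilyl)-N-isopropylcarbamate | CC(C)N([Si](C)(C)C(C)(C)C)C(=O)Oc1cc(OCOC)cc(OCOC)c1 | intermediate
17 | 2-lithio-3,5-bis(methoxymethoxy)phenyl N-(tert-butyldimethylsilyl)-N-isopropylcarbamate | CC(C)N([Si](C)(C)C(C)(C)C)C(=O)Oc1cc(OCOC)cc(OCOC)c1[Li] | intermediate
18 | 3,5-bis(methoxymethoxy)-2-(trimethylsilyl)phenyl N-(tert-butyldimethylsilyl)-N-isopropylcarbamate | CC(C)N([Si](C)(C)C(C)(C)C)C(=O)Oc1cc(OCOC)cc(OCOC)c1[Si](C)(C)C | intermediate
19 | 2-lithio-3,5-bis(methoxymethoxy)-6-(trimethylsilyl)phenyl N-(tert-butyldimethylsilyl)-N-isopropylcarbamate | CC(C)N([Si](C)(C)C(C)(C)C)C(=O)Oc1c([Li])c(OCOC)cc(OCOC)c1[Si](C)(C)C | intermediate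
20 | 2-iodo-3,5-bis(methoxymethoxy)-6-(trimethylsilyl)phenyl N-(tert-butyldimethylsilyl)-N-isopropylcarbamate | CC(C)N([Si](C)(C)C(C)(C)C)C(=O)Oc1c(I)c(OCOC)cc(OCOC)c1[Si](C)(C)C | intermediate
21 | 2-iodo-3,5-bis(methoxymethoxy)-6-(trimethylsilyl)phenyl N-isopropylcarbamate | CC(C)NC(=O)Oc1c(I)c(OCOC)cc(OCOC)c1[Si](C)(C)C | intermediate
22 | {(2S)-2-[(2R)-1-(tert-butyldimethylsilyloxy)propan-2-yl]-5-methylhex-4-en-1-yl}zinc iodide | I[Zn]C[C@@H](CC=C(C)C)[C@@H](C)CO[Si](C)(C)C(C)(C)C | intermediate
23 | 2-[(2R)-2-[(2R)-1-(tert-butyldimethylsilyloxy)propan-2-yl]-5-methylhex-4-en-1-yl]-3,5-bis(methoxymethoxy)-6-(trimethylsilyl)phenyl N-isopropylcarbamate | CC(C)NC(=O)Oc1c(C[C@@H](CC=C(C)C)[C@@H](C)CO[Si](C)(C)C(C)(C)C)c(OCOC)cc(OCOC)c1[Si](C)(C)C | intermediate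
24 | 2-[(2R)-2-[(2R)-1-(tert-butyldimethylsilyloxy)propan-2-yl]-5-methylhex-4-en-1-yl]-3,5-bis(methoxymethoxy)-6-(trimethylsilyl)phenol | Oc1c(C[C@@H](CC=C(C)C)[C@@H](C)CO[Si](C)(C)C(C)(C)C)c(OCOC)cc(OCOC)c1[Si](C)(C)C | intermediate
25 | 2-[(2R)-2-[(2R)-1-(tert-butyldimethylsilyloxy)propan-2-yl]-5-methylhex-4-en-1-yl]-3,5-bis(methoxymethoxy)-6-(trimethylsilyl)phenyl trifluoromethanesulfonate | C[Si](C)(C)c1c(OCOC)cc(OCOC)c(C[C@@H](CC=C(C)C)[C@@H](C)CO[Si](C)(C)C(C)(C)C)c1OS(=O)(=O)C(F)(F)F | intermediate
26 | 1-(2,4-dihydroxyphenyl)ethan-1-one | CC(=O)c1ccc(O)cc1O | starting material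
27 | 1-[2-hydroxy-4-(methoxymethoxy)phenyl]ethan-1-one | CC(=O)c1ccc(OCOC)cc1O | intermediate
28 | 1-[2-methoxy-4-(methoxymethoxy)phenyl]ethan-1-one | CC(=O)c1ccc(OCOC)cc1OC | intermediate
29 | methyl 3-[2-methoxy-4-(methoxymethoxy)phenyl]-3-oxopropanoate | COC(=O)CC(=O)c1ccc(OCOC)cc1OC | intermediate
30 | methyl (3S)-3-hydroxy-3-[2-methoxy-4-(methoxymethoxy)phenyl]propanoate | COc1cc(OCOC)ccc1[C@@H](O)CC(=O)OC | intermediate
31 | (3S)-3-hydroxy-N-methoxy-3-[2-methoxy-4-(methoxymethoxy)phenyl]-N-methylpropanamide | COc1cc(OCOC)ccc1[C@@H](O)CC(=O)N(C)OC | intermediate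
32 | sodium alkoxide of 31 | COc1cc(OCOC)ccc1[C@@H]([O-])CC(=O)N(C)OC.[Na+] | intermediate
33 | aryne from 25 (C4a≡C8a) | COCOC1=CC(OCOC)=C(C[C@@H](CC=C(C)C)[C@@H](C)CO[Si](C)(C)C(C)(C)C)C#C1 | intermediate
34 | sodium aryl anion (O1–C8a formed, carbanion at C4a) | COc1cc(OCOC)ccc1[C@H](CC(=O)N(C)OC)Oc1c(C[C@@H](CC=C(C)C)[C@@H](C)CO[Si](C)(C)C(C)(C)C)c(OCOC)cc(OCOC)[c-]1.[Na+] | intermediate
35 | sodium hemiaminal alkoxide (ring C closed, C4 bearing O− and N(OMe)Me) | COc1cc(OCOC)ccc1[C@@H]1CC([O-])(N(C)OC)c2c(OCOC)cc(OCOC)c(C[C@@H](CC=C(C)C)[C@@H](C)CO[Si](C)(C)C(C)(C)C)c2O1.[Na+] | intermediate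
36 | (2S)-8-[(2R)-2-[(2R)-1-(tert-butyldimethylsilyloxy)propan-2-yl]-5-methylhex-4-en-1-yl]-2-[2-methoxy-4-(methoxymethoxy)phenyl]-5,7-bis(methoxymethoxy)chroman-4-one | COc1cc(OCOC)ccc1[C@@H]1CC(=O)c2c(OCOC)cc(OCOC)c(C[C@@H](CC=C(C)C)[C@@H](C)CO[Si](C)(C)C(C)(C)C)c2O1 | intermediate
37 | (2S)-5,7-dihydroxy-8-[(2R)-2-[(2R)-1-hydroxypropan-2-yl]-5-methylhex-4-en-1-yl]-2-(4-hydroxy-2-methoxyphenyl)chroman-4-one (CNP0081318.1) | COc1cc(O)ccc1[C@@H]1CC(=O)c2c(O)cc(O)c(C[C@@H](CC=C(C)C)[C@@H](C)CO)c2O1 | target

**Step count and risks**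

Total step count: 18. Longest linear sequence: 10 steps (steps 1–6, 10, 11, 17, 18).

Steps most likely to fail:

1. Step 17 (proposed new method). The aryl anion may be protonated before it reaches the amide carbonyl, giving the open aryl ether. Attack of the hindered secondary alkoxide at C8a, next to the C8 side chain, may be slower than its attack on the sulfur or silicon of the precursor, and some addition at C4a may occur.
 Fallback (known chemistry), setting out from 25 and 30 and returning at 36: hydroxy ester 30 is dehydrated in one flask (MsCl, Et3N, CH2Cl2, 0 °C, then DBU) through the mesylate methyl (3S)-3-[2-methoxy-4-(methoxymethoxy)phenyl]-3-(methylsulfonyloxy)propanoate F1 to methyl (E)-3-[2-methoxy-4-(methoxymethoxy)phenyl]prop-2-enoate F2. LiOH in aqueous THF then gives (E)-3-[2-methoxy-4-(methoxymethoxy)phenyl]prop-2-enoic acid F3. Heating 25 with F3 and CsF in THF uses the known insertion of arynes into the C–O bond of carboxylic acids: the carboxylate adds through oxygen at C8a of aryne 33 and the aryl anion takes the acyl group to C4a. The resulting hydroxychalcone (E)-1-[3-[(2R)-2-[(2R)-1-(tert-butyldimethylsilyloxy)propan-2-yl]-5-methylhex-4-en-1-yl]-2-hydroxy-4,6-bis(methoxymethoxy)phenyl]-3-[2-methoxy-4-(methoxymethoxy)phenyl]prop-2-en-1-one F4 closes by oxa-Michael addition under the same basic conditions. This path does not control C2. It should give 36 together with its (2R)-epimer F5; the two are diastereomers because of the side-chain centres and are to be separated by preparative chromatography, with F5 re-equilibrated through F4 under mild base.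

2. Step 9. Lithiation between the two MOM ethers may compete with lithiation at the carbamate-flanked position in either metalation, and chlorosilane or lithium salts left from the first quench may disturb the second metalation in the same flask.
 Fallback, setting out from 14 and returning at 18: NBS with catalytic i-Pr2NH in CH2Cl2 at −78 °C, conditions that favour bromination ortho to a free phenol, should give 2-bromo-3,5-bis(methoxymethoxy)phenol F6. (Me3Si)2NH converts it into [2-bromo-3,5-bis(methoxymethoxy)phenoxy]trimethylsilane F7. n-BuLi (THF, −78 °C) effects bromine–lithium exchange to [2-lithio-3,5-bis(methoxymethoxy)phenoxy]trimethylsilane F8, which undergoes the retro-Brook oxygen-to-carbon silyl shift to lithium 3,5-bis(methoxymethoxy)-2-(trimethylsilyl)phenoxide F9. Addition of i-PrNCO to the same flask and a buffered quench give 3,5-bis(methoxymethoxy)-2-(trimethylsilyl)phenyl N-isopropylcarbamate F10, which is isolated. N-Silylation of F10 (TBSOTf, TMEDA, Et2O, 0 °C → rt) leads to 18, and the second metalation and iodine quench of step 9 follow on purified material. Here the position of silicon is fixed by the position of bromine, and only one metalation is run per flask.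

3. Step 10. Oxidative addition and transmetalation at the doubly ortho-substituted, electron-rich iodide may be slow, so that protonolysis of the alkylzinc by the carbamate N–H or reduction of the aryl iodide takes over.
 Fallback, setting out from 11 and 15 and returning at 23: alcohol 11 is converted (Tf2O, 2,6-lutidine, CH2Cl2, −78 °C) into (2S)-2-[(2R)-1-(tert-butyldimethylsilyloxy)propan-2-yl]-5-methylhex-4-en-1-yl trifluoromethanesulfonate F11. This is added at −78 °C, in place of iodine, to aryllithium 19, generated from 15 as in step 9. SN2 alkylation should give 2-[(2R)-2-[(2R)-1-(tert-butyldimethylsilyloxy)propan-2-yl]-5-methylhex-4-en-1-yl]-3,5-bis(methoxymethoxy)-6-(trimethylsilyl)phenyl N-(tert-butyldimethylsilyl)-N-isopropylcarbamate F12, and the acidic work-up gives 23. The polarity of the coupling is reversed and neither palladium nor zinc is involved.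

**Further compounds**

F1 | step 17 | methyl (3S)-3-[2-methoxy-4-(methoxymethoxy)phenyl]-3-(methylsulfonyloxy)propanoate | COc1cc(OCOC)ccc1[C@@H](OS(C)(=O)=O)CC(=O)OC
F2 | step 17 | methyl (E)-3-[2-methoxy-4-(methoxymethoxy)phenyl]prop-2-enoate | COC(=O)/C=C/c1ccc(OCOC)cc1OC
F3 | step 17 | (E)-3-[2-methoxy-4-(methoxymethoxy)phenyl]prop-2-enoic acid | OC(=O)/C=C/c1ccc(OCOC)cc1OC
F4 | step 17 | (E)-1-[3-[(2R)-2-[(2R)-1-(tert-butyldimethylsilyloxy)propan-2-yl]-5-methylhex-4-en-1-yl]-2-hydroxy-4,6-bis(methoxymethoxy)phenyl]-3-[2-methoxy-4-(methoxymethoxy)phenyl]prop-2-en-1-one | COc1cc(OCOC)ccc1/C=C/C(=O)c1c(OCOC)cc(OCOC)c(C[C@@H](CC=C(C)C)[C@@H](C)CO[Si](C)(C)C(C)(C)C)c1O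
F5 | step 17 | (2R)-epimer of 36 | COc1cc(OCOC)ccc1[C@H]1CC(=O)c2c(OCOC)cc(OCOC)c(C[C@@H](CC=C(C)C)[C@@H](C)CO[Si](C)(C)C(C)(C)C)c2O1
F6 | step 9 | 2-bromo-3,5-bis(methoxymethoxy)phenol | Oc1cc(OCOC)cc(OCOC)c1Br
F7 | step 9 | [2-bromo-3,5-bis(methoxymethoxy)phenoxy]trimethylsilane | C[Si](C)(C)Oc1cc(OCOC)cc(OCOC)c1Br
F8 | step 9 | [2-lithio-3,5-bis(methoxymethoxy)phenoxy]trimethylsilane | C[Si](C)(C)Oc1cc(OCOC)cc(OCOC)c1[Li]
F9 | step 9 | lithium 3,5-bis(methoxymethoxy)-2-(trimethylsilyl)phenoxide | [Li+].[O-]c1cc(OCOC)cc(OCOC)c1[Si](C)(C)C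
F10 | step 9 | 3,5-bis(methoxymethoxy)-2-(trimethylsilyl)phenyl N-isopropylcarbamate | CC(C)NC(=O)Oc1cc(OCOC)cc(OCOC)c1[Si](C)(C)C
F11 | step 10 | (2S)-2-[(2R)-1-(tert-butyldimethylsilyloxy)propan-2-yl]-5-methylhex-4-en-1-yl trifluoromethanesulfonate | FC(F)(F)S(=O)(=O)OC[C@@H](CC=C(C)C)[C@@H](C)CO[Si](C)(C)C(C)(C)C
F12 | step 10 | 2-[(2R)-2-[(2R)-1-(tert-butyldimethylsilyloxy)propan-2-yl]-5-methylhex-4-en-1-yl]-3,5-bis(methoxymethoxy)-6-(trimethylsilyl)phenyl N-(tert-butyldimethylsilyl)-N-isopropylcarbamate | CC(C)N([Si](C)(C)C(C)(C)C)C(=O)Oc1c(C[C@@H](CC=C(C)C)[C@@H](C)CO[Si](C)(C)C(C)(C)C)c(OCOC)cc(OCOC)c1[Si](C)(C)C
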